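Ring B (C5–C6–C7–C8–C9–C10) carries oxygen at C6 and at the C8 carbinol, a 1,3-relationship across C7 that is an aldol retron. The route therefore keeps ring B open until late and closes it by intramolecular aldol condensation of a 7,8-seco-6,8-diketone: the C7 methyl of a C6 acetyl group attacks the C8 methyl ketone, and the basic medium also secures the trans ring fusion at C5. The resulting 7-en-6-one accepts both oxygen functions from the α face. The precursor is a monocyclic cyclohexane whose C10 quaternary centre and C9 are set together by an Ireland–Claisen rearrangement of an (R)-allylic ester made from β-cyclocitral.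

Key step: step 8

Remark: carbon locants (C1–C20) and α/β descriptors follow labdane numbering throughout, also for the monocyclic 7,8-seco intermediates; all starting materials and reagents named are taken to be commercial.

Step 1
Reactants: 1 β-cyclocitral (2,6,6-trimethylcyclohex-1-ene-1-carbaldehyde)
Product: 2 rac-1-(2,6,6-trimethylcyclohex-1-en-1-yl)ethan-1-ol
Conditions: MeMgBr, Et2O, 0 °C → rt; H2O
Reagents that add atoms: methylmagnesium bromide, C[Mg]Br
Why: 1,2-Grignard addition to the hindered enal should give the allylic alcohol, whose configuration does not matter because it is erased in step 2.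

Step 2
Reactants: 2 rac-1-(2,6,6-trimethylcyclohex-1-en-1-yl)ethan-1-ol
Product: 3 1-(2,6,6-trimethylcyclohex-1-en-1-yl)ethan-1-one
Conditions: Dess–Martin periodinane, NaHCO3, CH2Cl2, rt
Reagents that add atoms: none
Why: Dess–Martin oxidation of the secondary allylic alcohol should give the enone under neutral conditions that leave the tetrasubstituted alkene untouched.

Step 3
Reactants: 3 1-(2,6,6-trimethylcyclohex-1-en-1-yl)ethan-1-one
Product: 4 (1R)-1-(2,6,6-trimethylcyclohex-1-en-1-yl)ethan-1-ol
Conditions: (S)-1-methyl-3,3-diphenyltetrahydro-1H,3H-pyrrolo[1,2-c][1,3,2]oxazaborole [(S)-Me-CBS, 10 mol %], BH3·SMe2, THF, −20 °C; MeOH, aqueous work-up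
Reagents that add atoms: none
Why: Corey–Bakshi–Shibata reduction, in which the (S)-oxazaborolidine distinguishes the bulky trimethylcyclohexenyl group from methyl and should deliver hydride to give the (R)-carbinol (future C6), the only stereocentre set by an external chiral reagent.

Step 4
Reactants: 4 (1R)-1-(2,6,6-trimethylcyclohex-1-en-1-yl)ethan-1-ol; 5 4-(benzyloxy)butanoic acid
Product: 6 (1R)-1-(2,6,6-trimethylcyclohex-1-en-1-yl)ethyl 4-(benzyloxy)butanoate
Conditions: N,N'-dicyclohexylcarbodiimide, 4-(dimethylamino)pyridine, CH2Cl2, 0 °C → rt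
Reagents that add atoms: none
Why: Steglich esterification should acylate the hindered secondary allylic alcohol without touching its stereocentre.

Step 5
Reactants: 6 (1R)-1-(2,6,6-trimethylcyclohex-1-en-1-yl)ethyl 4-(benzyloxy)butanoate
Product: 9 (2R)-4-(benzyloxy)-2-[(1R,2E)-2-ethylidene-1,3,3-trimethylcyclohexyl]butanoic acid, via Z-silyl ketene acetal 7 (not isolated), via trimethylsilyl ester 8 (not isolated)
Conditions: LiN(i-Pr)2, THF/DMPU, −78 °C; Me3SiCl, −78 °C → 65 °C; H2O/MeOH work-up
Reagents that add atoms: none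
Why: Ireland–Claisen rearrangement, in which the Z-silyl ketene acetal 7 (chain cis to OSiMe3, favoured by the DMPU co-solvent) should react through a chair transition state with H-6 eclipsing the ring alkene to avoid allylic strain with the C10 methyl, so that the (R)-carbinol configuration is transferred suprafacially to the quaternary C10 and the enolate geometry sets C9 as R.

Step 6
Reactants: 9 (2R)-4-(benzyloxy)-2-[(1R,2E)-2-ethylidene-1,3,3-trimethylcyclohexyl]butanoic acid
Product: 10 (3R)-5-(benzyloxy)-3-[(1R,2E)-2-ethylidene-1,3,3-trimethylcyclohexyl]pentan-2-one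
Conditions: MeLi (2.5 equiv), Et2O, 0 °C → rt; inverse quench into ice-water
Reagents that add atoms: methyllithium, [Li]C
Why: Addition of methyllithium to the lithium carboxylate gives a gem-dialkoxide that collapses to the C8 methyl ketone only on work-up, so over-addition and C9 epimerisation should be avoided.

Step 7
Reactants: 10 (3R)-5-(benzyloxy)-3-[(1R,2E)-2-ethylidene-1,3,3-trimethylcyclohexyl]pentan-2-one
Product: 12 (3R)-3-[(1R,2S)-2-acetyl-1,3,3-trimethylcyclohexyl]-5-(benzyloxy)pentan-2-one (12-benzyloxy-7,8-seco-13,14,15,16-tetranorlabdane-6,8-dione), via bis-borane adduct 11 (not isolated)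
Conditions: BH3·THF (excess), THF, 0 → 45 °C; then N-methylmorpholine N-oxide (excess), (n-Pr4N)RuO4 (5 mol %), 4 Å molecular sieves, CH2Cl2, rt
Reagents that add atoms: N-methylmorpholine N-oxide, C[N+]1([O-])CCOCC1
Why: Hydroboration–oxidation, in which borane reduces the C8 ketone and adds across the ethylidene group with boron on C6 from the face opposite the axial methyl groups on C4 and C10 (H-5 trans to the C10 methyl), after which the amine oxide oxidises the C–B bond and the perruthenate-catalysed oxidation turns both carbinols into ketones.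

Step 8
Reactants: 12 (3R)-3-[(1R,2S)-2-acetyl-1,3,3-trimethylcyclohexyl]-5-(benzyloxy)pentan-2-one
Product: 14 12-benzyloxy-13,14,15,16-tetranorlabd-7-en-6-one (5α-H, 9α-H), via aldol 13 (not isolated)
Conditions: KOH, MeOH, 0 °C → rt
Reagents that add atoms: none
Why: Hydroxide reversibly forms the enolates of 12; the C7 enolate of the C6 acetyl group adds to the C8 carbonyl through a six-membered chair-like transition state, and E1cB loss of water from aldol 13 makes the closure irreversible (intramolecular aldol condensation, the ring-forming half of a Robinson annulation). Ring B is closed in the 6-(enolendo)-exo-trig mode. No stereocentre is created, since C8 becomes trigonal; the existing C5 centre, α to the C6 carbonyl, is under thermodynamic control and should settle as the trans-fused 5α-H isomer, so any C5 epimer carried from step 7 converges. The step needs regioselectivity between the two methyl ketones: the alternative C17-to-C6 closure would attack the carbonyl flanked by the quaternary C4 and C10 and would place a vinylic methyl against the C4 gem-dimethyl group, so the C7-to-C8 mode should dominate both kinetically and thermodynamically. It also needs C9 to stay intact, which the mild base at or below room temperature and the hindered tertiary C9–H next to quaternary C10 should secure.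

Step 9
Reactants: 14 12-benzyloxy-13,14,15,16-tetranorlabd-7-en-6-one
Product: 15 12-benzyloxy-7α,8α-epoxy-13,14,15,16-tetranorlabdan-6-one
Conditions: 30% aq. H2O2, NaOH, MeOH, 0 °C → rt
Reagents that add atoms: hydrogen peroxide, OO
Why: Weitz–Scheffer nucleophilic epoxidation, in which hydroperoxide should add to C8 from the α face, away from the axial C10 methyl and the β-oriented C9 chain, so that the new C8–O bond is α.

Step 10
Reactants: 15 12-benzyloxy-7α,8α-epoxy-13,14,15,16-tetranorlabdan-6-one
Product: 17 13,14,15,16-tetranorlabdane-6α,8α,12-triol, via hydroxy ketone 16 (not isolated)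
Conditions: Li, liq. NH3/THF/EtOH, −78 → −33 °C; then H2O
Reagents that add atoms: none
Why: Dissolving-metal reduction, in which two-electron cleavage of the C7–O bond keeps the 8α-oxygen, reduction of the C6 ketone under thermodynamic control should give the equatorial 6α-alcohol, and the benzyl ether is cleaved in the same operation.

Step 11
Reactants: 17 13,14,15,16-tetranorlabdane-6α,8α,12-triol
Product: 19 6α-hydroxy-13,14,15,16-tetranorlabdan-12,8α-olide (6α-hydroxysclareolide), via lactol 18 (not isolated)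
Conditions: 2,2,6,6-tetramethylpiperidin-1-oxyl (TEMPO, 10 mol %), PhI(OAc)2 (2.2 equiv), CH2Cl2, rt
Reagents that add atoms: none
Why: Nitroxyl-catalysed oxidation is selective for the primary alcohol, the aldehyde is trapped by the 8α-hydroxyl as a lactol that is oxidised on to the γ-lactone, and the hindered secondary 6α-hydroxyl should remain.

Step 12
Reactants: 19 6α-hydroxy-13,14,15,16-tetranorlabdan-12,8α-olide
Product: 18 8α,12-epoxy-13,14,15,16-tetranorlabdane-6α,12-diol (lactol, C12 epimers)
Conditions: i-Bu2AlH (2.5 equiv), CH2Cl2, −78 °C; aq. potassium sodium tartrate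
Reagents that add atoms: none
Why: Partial reduction of the γ-lactone with i-Bu2AlH at low temperature should stop at the aluminium hemiacetal and give the lactol.

Step 13
Reactants: 18 8α,12-epoxy-13,14,15,16-tetranorlabdane-6α,12-diol
Product: 20 (12Z)-13-iodo-14,15-dinorlabd-12-ene-6α,8α-diol
Conditions: EtPPh3I, n-BuLi, THF, 0 °C; I2, −78 °C; NaN(SiMe3)2, −78 → −20 °C; then 18 (as its sodium alkoxide), −78 °C → rt
Reagents that add atoms: ethyltriphenylphosphonium iodide, CC[P+](c1ccccc1)(c1ccccc1)c1ccccc1.[I-]; iodine, II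
Why: Stork–Zhao-type Wittig olefination, in which the α-iodo ylide reacts with the open hydroxy-aldehyde form of the lactol and should give the trisubstituted Z-iodoalkene (iodine cis to C11) under kinetic control.

Step 14
Reactants: 20 (12Z)-13-iodo-14,15-dinorlabd-12-ene-6α,8α-diol
Product: 21 (12Z)-labda-12,14-diene-6α,8α-diol
Conditions: CH2=CHSnBu3, Pd(PPh3)4 (5 mol %), CuI (10 mol %), DMF, rt
Reagents that add atoms: tributyl(vinyl)stannane, C=C[Sn](CCCC)(CCCC)CCCC
Why: Stille cross-coupling of the alkenyl iodide proceeds with retention of alkene geometry and should give the 12Z diene.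

Step 15
Reactants: 21 (12Z)-labda-12,14-diene-6α,8α-diol
Product: 22 (12Z)-8α-hydroxylabda-12,14-dien-6α-yl (2Z)-2-methylbut-2-enoate
Conditions: angelic acid, 2,4,6-trichlorobenzoyl chloride, Et3N, toluene, rt; then 21, 80 °C
Reagents that add atoms: angelic acid [(2Z)-2-methylbut-2-enoic acid], C/C=C(/C)C(=O)O
Why: Yamaguchi-type esterification through the mixed anhydride should acylate the secondary 6α-hydroxyl in preference to the tertiary 8α-hydroxyl, and the absence of a nucleophilic pyridine catalyst should preserve the Z geometry of the angelate.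

Compound list
1 | β-cyclocitral (2,6,6-trimethylcyclohex-1-ene-1-carbaldehyde) | O=CC1=C(C)CCCC1(C)C | starting material
2 | rac-1-(2,6,6-trimethylcyclohex-1-en-1-yl)ethan-1-ol | CC(O)C1=C(C)CCCC1(C)C | intermediate
3 | 1-(2,6,6-trimethylcyclohex-1-en-1-yl)ethan-1-one | CC(=O)C1=C(C)CCCC1(C)C | intermediate
4 | (1R)-1-(2,6,6-trimethylcyclohex-1-en-1-yl)ethan-1-ol | C[C@@H](O)C1=C(C)CCCC1(C)C | intermediate
5 | 4-(benzyloxy)butanoic acid | OC(=O)CCCOCc1ccccc1 | starting material
6 | (1R)-1-(2,6,6-trimethylcyclohex-1-en-1-yl)ethyl 4-(benzyloxy)butanoate | C[C@@H](OC(=O)CCCOCc1ccccc1)C1=C(C)CCCC1(C)C | intermediate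
7 | Z-trimethylsilyl ketene acetal of 6 (CH2CH2OBn cis to OSiMe3) | C[C@@H](O/C(O[Si](C)(C)C)=C/CCOCc1ccccc1)C1=C(C)CCCC1(C)C | intermediate
8 | trimethylsilyl ester of acid 9 | c1ccccc1COCC[C@@H](C(=O)O[Si](C)(C)C)[C@@]2(C)CCCC(C)(C)/C2=C\C | intermediate
9 | (2R)-4-(benzyloxy)-2-[(1R,2E)-2-ethylidene-1,3,3-trimethylcyclohexyl]butanoic acid | c1ccccc1COCC[C@@H](C(=O)O)[C@@]2(C)CCCC(C)(C)/C2=C\C | intermediate
10 | (3R)-5-(benzyloxy)-3-[(1R,2E)-2-ethylidene-1,3,3-trimethylcyclohexyl]pentan-2-one | c1ccccc1COCC[C@@H](C(C)=O)[C@@]2(C)CCCC(C)(C)/C2=C\C | intermediate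
11 | bis-borane adduct of 10 (BH2 on C6, OBH2 on C8; idealised monomer, carbinol and boryl centres undefined) | c1ccccc1COCC[C@@H](C(C)OB)[C@@]2(C)CCCC(C)(C)[C@@H]2C(C)B | intermediate
12 | (3R)-3-[(1R,2S)-2-acetyl-1,3,3-trimethylcyclohexyl]-5-(benzyloxy)pentan-2-one | c1ccccc1COCC[C@@H](C(C)=O)[C@@]2(C)CCCC(C)(C)[C@@H]2C(C)=O | intermediate
13 | 12-benzyloxy-8-hydroxy-13,14,15,16-tetranorlabdan-6-one (aldol, C8 epimers) | c1ccccc1COCC[C@@H]1[C@@]2(C)CCCC(C)(C)[C@@H]2C(=O)CC1(C)O | intermediate
14 | 12-benzyloxy-13,14,15,16-tetranorlabd-7-en-6-one | c1ccccc1COCC[C@@H]1[C@@]2(C)CCCC(C)(C)[C@@H]2C(=O)C=C1C | intermediate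
15 | 12-benzyloxy-7α,8α-epoxy-13,14,15,16-tetranorlabdan-6-one | c1ccccc1COCC[C@@H]1[C@@]2(C)CCCC(C)(C)[C@@H]2C(=O)[C@H]3O[C@@]13C | intermediate
16 | 12-benzyloxy-8α-hydroxy-13,14,15,16-tetranorlabdan-6-one | c1ccccc1COCC[C@@H]1[C@@]2(C)CCCC(C)(C)[C@@H]2C(=O)C[C@@]1(C)O | intermediate
17 | 13,14,15,16-tetranorlabdane-6α,8α,12-triol | OCC[C@@H]1[C@@]2(C)CCCC(C)(C)[C@@H]2[C@@H](O)C[C@@]1(C)O | intermediate
18 | 8α,12-epoxy-13,14,15,16-tetranorlabdane-6α,12-diol (lactol, C12 epimers) | OC1C[C@@H]2[C@@]3(C)CCCC(C)(C)[C@@H]3[C@@H](O)C[C@@]2(C)O1 | intermediate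
19 | 6α-hydroxy-13,14,15,16-tetranorlabdan-12,8α-olide | O=C1C[C@@H]2[C@@]3(C)CCCC(C)(C)[C@@H]3[C@@H](O)C[C@@]2(C)O1 | intermediate
20 | (12Z)-13-iodo-14,15-dinorlabd-12-ene-6α,8α-diol | I/C(C)=C\C[C@@H]1[C@@]2(C)CCCC(C)(C)[C@@H]2[C@@H](O)C[C@@]1(C)O | intermediate
21 | (12Z)-labda-12,14-diene-6α,8α-diol | C=C/C(C)=C\C[C@@H]1[C@@]2(C)CCCC(C)(C)[C@@H]2[C@@H](O)C[C@@]1(C)O | intermediate
22 | (1R,2R,4S,4aS,8aS)-2-hydroxy-2,5,5,8a-tetramethyl-1-[(2Z)-3-methylpenta-2,4-dien-1-yl]decahydronaphthalen-4-yl (2Z)-2-methylbut-2-enoate | C=C/C(C)=C\C[C@@H]1[C@@]2(C)CCCC(C)(C)[C@@H]2[C@@H](OC(=O)/C(C)=C\C)C[C@@]1(C)O | target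

Total step count: 15. Longest linear sequence: 15 steps (1 → 22).

Steps most likely to fail

Step 5 (Ireland–Claisen rearrangement). Enolisation may not give the Z ketene acetal cleanly, or the crowded chair transition state may give way to competing pathways, so that C9 is set with poor selectivity or the ester fragments instead of rearranging. The fallback sets out from 4 and returns at 12. Heating 4 with triethyl orthoacetate and a trace of propanoic acid (Johnson–Claisen rearrangement) transfers chirality to C10 alone and gives ethyl 2-[(1R,2E)-2-ethylidene-1,3,3-trimethylcyclohexyl]acetate F1. Hydroboration–oxidation (BH3·THF; NaOH, H2O2) gives the hydroxy ester ethyl 2-[2-(1-hydroxyethyl)-1,3,3-trimethylcyclohexyl]acetate F2 (H-5 trans to the C10 methyl). Catalytic TsOH closes it to the trans-fused δ-lactone 1,4a,8,8-tetramethyloctahydro-3H-isochromen-3-one F3, a temporary ring that holds C9 in a rigid frame. Its lithium enolate is alkylated with 2-(benzyloxy)ethyl iodide anti to the angular methyl to give the 9α-[2-(benzyloxy)ethyl] lactone F4. Re-enolisation with LiN(i-Pr)2 and kinetic protonation from the same open face should place the chain β, giving the 9β-[2-(benzyloxy)ethyl] lactone F5. One equivalent of MeLi at −78 °C opens it to the hydroxy ketone (3R)-5-(benzyloxy)-3-[2-(1-hydroxyethyl)-1,3,3-trimethylcyclohexyl]pentan-2-one F6, and Dess–Martin oxidation returns to diketone 12.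

Step 8 (aldol ring closure). The ring may close in the wrong sense (C17 enolate onto the C6 carbonyl), or base may epimerise C9 before or after closure. The fallback sets out from 10 and returns at 14. The C8 ketone of 10 is masked with ethylene glycol and catalytic TsOH as the ethylene ketal of 10 F7. The one-pot hydroboration–oxidation of step 7 then gives the C6 methyl ketone with the C8 ketal intact F8, in which C7 is the only enolisable methyl. Kinetic enolisation (LiN(i-Pr)2, Me3SiCl, −78 °C) gives the C6 trimethylsilyl enol ether F9. TiCl4 in CH2Cl2 at −78 °C then promotes an intramolecular Mukaiyama aldol reaction onto the ketal, which closes the same C7–C8 bond regiospecifically and without base to give 12-benzyloxy-8-(2-hydroxyethoxy)-13,14,15,16-tetranorlabdan-6-one F10. DBU in warm toluene eliminates ethylene glycol and gives enone 14.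

Step 13 (iodo-olefination of the lactol). The thermally labile α-iodo ylide may decompose before the lactol opens to the hydroxy aldehyde, or Z/E control may erode at the temperature the opening needs. The fallback sets out from 18 and returns at 21, bypassing 20. Still–Gennari olefination of 18 with methyl 2-[bis(2,2,2-trifluoroethoxy)phosphoryl]propanoate (KN(SiMe3)2, 18-crown-6, THF) gives methyl (12Z)-6α,8α-dihydroxy-15-norlabd-12-en-14-oate F11. i-Bu2AlH reduces it to (12Z)-15-norlabd-12-ene-6α,8α,14-triol F12. MnO2 oxidises only the allylic hydroxyl to (12Z)-6α,8α-dihydroxy-15-norlabd-12-en-14-al F13, and Wittig methylenation with Ph3P=CH2 gives diene 21.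

Further compounds
F1 | step 5 | ethyl 2-[(1R,2E)-2-ethylidene-1,3,3-trimethylcyclohexyl]acetate | CCOC(=O)C[C@@]1(C)CCCC(C)(C)/C1=C\C
F2 | step 5 | ethyl 2-[2-(1-hydroxyethyl)-1,3,3-trimethylcyclohexyl]acetate (H-5 trans to C10 methyl, carbinol centre undefined) | CCOC(=O)C[C@@]1(C)CCCC(C)(C)[C@@H]1C(C)O
F3 | step 5 | trans-fused δ-lactone 1,4a,8,8-tetramethyloctahydro-3H-isochromen-3-one | O=C1C[C@@]2(C)CCCC(C)(C)[C@@H]2C(C)O1
F4 | step 5 | 9α-[2-(benzyloxy)ethyl] lactone (chain anti to the angular methyl) | O=C1[C@@H](CCOCc3ccccc3)[C@@]2(C)CCCC(C)(C)[C@@H]2C(C)O1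
F5 | step 5 | 9β-[2-(benzyloxy)ethyl] lactone | O=C1[C@H](CCOCc3ccccc3)[C@@]2(C)CCCC(C)(C)[C@@H]2C(C)O1
F6 | step 5 | (3R)-5-(benzyloxy)-3-[2-(1-hydroxyethyl)-1,3,3-trimethylcyclohexyl]pentan-2-one | CC(=O)[C@H](CCOCc1ccccc1)[C@@]2(C)CCCC(C)(C)[C@@H]2C(C)O
F7 | step 8 | ethylene ketal of 10 | c1ccccc1COCC[C@@H](C2(C)OCCO2)[C@@]3(C)CCCC(C)(C)/C3=C\C
F8 | step 8 | C6 methyl ketone with C8 ethylene ketal | c1ccccc1COCC[C@@H](C2(C)OCCO2)[C@@]3(C)CCCC(C)(C)[C@@H]3C(C)=O
F9 | step 8 | C6 trimethylsilyl enol ether of F8 | c1ccccc1COCC[C@@H](C2(C)OCCO2)[C@@]3(C)CCCC(C)(C)[C@@H]3C(=C)O[Si](C)(C)C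
F10 | step 8 | 12-benzyloxy-8-(2-hydroxyethoxy)-13,14,15,16-tetranorlabdan-6-one (C8 epimers) | c1ccccc1COCC[C@@H]1[C@@]2(C)CCCC(C)(C)[C@@H]2C(=O)CC1(C)OCCO
F11 | step 13 | methyl (12Z)-6α,8α-dihydroxy-15-norlabd-12-en-14-oate | COC(=O)/C(C)=C\C[C@@H]1[C@@]2(C)CCCC(C)(C)[C@@H]2[C@@H](O)C[C@@]1(C)O
F12 | step 13 | (12Z)-15-norlabd-12-ene-6α,8α,14-triol | OC/C(C)=C\C[C@@H]1[C@@]2(C)CCCC(C)(C)[C@@H]2[C@@H](O)C[C@@]1(C)O
F13 | step 13 | (12Z)-6α,8α-dihydroxy-15-norlabd-12-en-14-al | O=C/C(C)=C\C[C@@H]1[C@@]2(C)CCCC(C)(C)[C@@H]2[C@@H](O)C[C@@]1(C)O
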